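**Plan**
- Cuts: the acetates and the C15 silyl ether come off last. C12–C13 (B-alkyl Suzuki) and C11=C12 (Wittig) are cut next, leaving a drimane whose C11 is a carbonyl carbon. C7–O, C6–H and C5–H trace back to a C5=C6 silyl enol ether. C7–C8 and C9–C10 of ring B fall in one Diels–Alder cut.
- Enabling feature: on ring A the C2 oxygen and the C10–C9 bond are 1,3-cis (both α). C11 can therefore be carried as a C2 ester that holds the C8≡C9 alkyne under C10 of a C7=C6–C5=C10 diene built on ring A.
- Forward order: ring A is bought, and C6/C7 are added by Stille coupling. Ring B and a temporary bridging δ-lactone ring close together. The lactone is opened by hydride before C5 becomes a stereocentre, because the bridge holds C9 axial on ring A and would allow only a cis ring fusion. The chain then grows C11 → C12 → C13–C16.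
- Stereochemistry: C2 comes from actinol, and C10 is relayed from C2 through the tether. C5, C7 and C6 arise in turn by α-face attack (proton, oxygen, hydride) on a decalin whose β face carries the axial C4β and C10β methyls. The E alkene comes from a syn hydrozirconation.

Key step: step 7

Remark: the target SMILES is read as 2α,6β,7α-triacetoxy, 5α-H, 10β-methyl (normal labdane series), 13E. Labdane numbering is used for all bicyclic compounds, and α is the face opposite the C10 methyl.

**Step 1**
Reactants: 1 (4R,6R)-4-hydroxy-2,2,6-trimethylcyclohexan-1-one (actinol)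
Product: 2 (4R,6R)-4-(tert-butyldimethylsilyloxy)-2,2,6-trimethylcyclohexan-1-one
Conditions: TBSCl, imidazole, DMF, rt
Reagents that add atoms: tert-butyldimethylsilyl chloride, CC(C)(C)[Si](C)(C)Cl
Why: Imidazole-promoted silyl ether formation masks the only hydroxyl so that the strong base of the next step meets the ketone alone, and no stereocentre is touched.

**Step 2**
Reactants: 2 (4R,6R)-4-(tert-butyldimethylsilyloxy)-2,2,6-trimethylcyclohexan-1-one
Product: 4 (R)-4-(tert-butyldimethylsilyloxy)-2,6,6-trimethylcyclohex-1-en-1-yl trifluoromethanesulfonate, via lithium enolate 3 (not isolated)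
Conditions: LiN(i-Pr)2, THF, −78 → 0 °C; PhNTf2, −78 °C → rt
Reagents that add atoms: N-phenylbis(trifluoromethanesulfonimide), O=S(=O)(N(c1ccccc1)S(=O)(=O)C(F)(F)F)C(F)(F)F
Why: In this enol triflate formation the ketone has a single α-hydrogen, so only the tetrasubstituted enolate can form and is trapped on oxygen, which erases the methyl-bearing stereocentre on purpose and leaves the carbinol centre intact.

**Step 3**
Reactants: 4 (R)-4-(tert-butyldimethylsilyloxy)-2,6,6-trimethylcyclohex-1-en-1-yl trifluoromethanesulfonate; 5 tributyl(1-ethoxyvinyl)stannane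
Product: 6 (R)-tert-butyl{[4-(1-ethoxyvinyl)-3,5,5-trimethylcyclohex-3-en-1-yl]oxy}dimethylsilane
Conditions: Pd2(dba)3 (cat.), AsPh3, LiCl, NMP, 70 °C
Reagents that add atoms: none
Why: Stille coupling of a vinyl triflate with an α-alkoxyvinylstannane, run with the weakly bound AsPh3 ligand and LiCl that suit hindered 2,6,6-trimethylcyclohexenyl triflates, installs C6 and C7 as a masked acetyl group.

**Step 4**
Reactants: 6 (R)-tert-butyl{[4-(1-ethoxyvinyl)-3,5,5-trimethylcyclohex-3-en-1-yl]oxy}dimethylsilane
Product: 7 (R)-1-(4-hydroxy-2,6,6-trimethylcyclohex-1-en-1-yl)ethan-1-one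
Conditions: 2 M HCl, THF, rt
Reagents that add atoms: water, O
Why: In this acid hydrolysis the 2-ethoxydiene is protonated at its terminal carbon and collapses to the methyl ketone while the same aqueous acid cleaves the secondary TBS ether, so both unmaskings happen in one operation without touching the carbinol centre.

**Step 5**
Reactants: 7 (R)-1-(4-hydroxy-2,6,6-trimethylcyclohex-1-en-1-yl)ethan-1-one; 8 but-2-ynoic acid
Product: 9 (R)-4-acetyl-3,5,5-trimethylcyclohex-3-en-1-yl but-2-ynoate
Conditions: DCC, DMAP (cat.), CH2Cl2, 0 °C → rt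
Reagents that add atoms: none
Why: Steglich esterification acylates the oxygen with retention because the C–O bond is not broken, and low temperature with only catalytic DMAP keeps the ynoate from isomerising to the allenoate.

**Step 6**
Reactants: 9 (R)-4-acetyl-3,5,5-trimethylcyclohex-3-en-1-yl but-2-ynoate
Product: 10 (R)-4-[1-(tert-butyldimethylsilyloxy)vinyl]-3,5,5-trimethylcyclohex-3-en-1-yl but-2-ynoate
Conditions: TBSOTf, Et3N, CH2Cl2, −78 → 0 °C
Reagents that add atoms: tert-butyldimethylsilyl trifluoromethanesulfonate, CC(C)(C)[Si](C)(C)OS(=O)(=O)C(F)(F)F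
Why: Soft enolisation with a silyl triflate and a tertiary amine takes a proton from the acetyl CH3, because the crowded enone is twisted out of conjugation and its γ-hydrogens are not activated, and so gives the cross-conjugated 2-silyloxydiene without a base strong enough to harm the ynoate.

**Step 7**
Reactants: 10 (R)-4-[1-(tert-butyldimethylsilyloxy)vinyl]-3,5,5-trimethylcyclohex-3-en-1-yl but-2-ynoate
Product: 11 6-(tert-butyldimethylsilyloxy)drima-5,8-dien-11,2α-olide (10β-methyl)
Conditions: degassed toluene (0.01 M), BHT (cat.), base-washed sealed tube, 180 °C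
Reagents that add atoms: none
Why: On heating, the diene C7=C6(OTBS)–C5=C10 and the tethered alkyne C8≡C9 combine in a concerted, asynchronous [4+2] cycloaddition in which the nucleophilic enol-ether terminus C7 bonds to the electrophilic ynoate β-carbon C8 and the α-carbon C9 bonds to the fully substituted C10. The closest known reactions are the Diels–Alder additions of alkynoates to 1-vinyl-2,6,6-trimethylcyclohexenes that build the drimane skeleton and their ester-tethered intramolecular variants anchored on the allylic ring A oxygen, which give fused γ-lactones; here the anchor sits one carbon further round ring A. Ring B closes as a cyclohexa-1,4-diene through both new σ bonds, and the δ-lactone closes through C9–C10 as the six-membered tether ring (C10, C1, C2, O, C11, C9) of a type 1 intramolecular Diels–Alder reaction, bridged with ring A as a 2-oxabicyclo[3.3.1]nonan-3-one whose carbocyclic half can relax to a boat that turns the C4 methyls away from the lactone. C10 is the only new stereocentre and is controlled by C2: with O2 pseudoaxial on the ring A half-chair the three-atom arm O–C11–C9 reaches C10 only from the α face, so the C10 methyl is left on the β face. The step needs regioselectivity, which the tether secures (the crossed mode would require a seven-membered tether ring and a bond between the methyl-bearing C8 and C10) and the matched polarity reinforces, and it needs the cycloaddition to outrun the 1,5-hydrogen shift from the C10 methyl to C7 and adventitious hydrolysis of the enol silane, which dilution, a radical inhibitor and acid-free glass are meant to ensure. The alkyne oxidation level leaves C8=C9 with its methyl group and C11 in place, and the enol silane keeps C6 as a masked ketone.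

**Step 8**
Reactants: 11 6-(tert-butyldimethylsilyloxy)drima-5,8-dien-11,2α-olide
Product: 12 6-(tert-butyldimethylsilyloxy)drima-5,8-diene-2α,11-diol
Conditions: LiAlH4, Et2O, 0 °C; H2O/aq NaOH work-up
Reagents that add atoms: none
Why: In this hydride reduction of an α,β-unsaturated lactone the fully substituted β-carbon C8 blocks conjugate addition, so LiAlH4 gives the allylic C11 alcohol and frees O2, releasing ring A from the bridge, while the TBS enol ether is inert to hydride and to the basic work-up.

**Step 9**
Reactants: 12 6-(tert-butyldimethylsilyloxy)drima-5,8-diene-2α,11-diol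
Product: 13 2α-hydroxy-6-(tert-butyldimethylsilyloxy)drima-5,8-dien-11-al
Conditions: MnO2, CH2Cl2, rt
Reagents that add atoms: none
Why: Chemoselective MnO2 oxidation takes the primary allylic C11 alcohol to the enal and leaves the saturated secondary C2 alcohol and the enol silane alone.

**Step 10**
Reactants: 13 2α-hydroxy-6-(tert-butyldimethylsilyloxy)drima-5,8-dien-11-al
Product: 14 6-(tert-butyldimethylsilyloxy)-13,14,15,16-tetranorlabda-5,8,11-trien-2α-ol
Conditions: Ph3PCH3Br, KOt-Bu, THF, 0 °C; then 13, −78 → 0 °C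
Reagents that add atoms: methyltriphenylphosphonium bromide, C[P+](c1ccccc1)(c1ccccc1)c1ccccc1.[Br-]
Why: Wittig methylenation, well established for hindered β-cyclocitral-type enals, adds C12, since carbonyl addition of the unstabilised ylide at low temperature should outrun removal of the doubly allylic C7 protons and excess ylide covers the free hydroxyl.

**Step 11**
Reactants: 15 but-2-yn-1-ol
Product: 16 (but-2-yn-1-yloxy)(tert-butyl)diphenylsilane
Conditions: TBDPSCl, imidazole, CH2Cl2, rt
Reagents that add atoms: tert-butyldiphenylsilyl chloride, CC(C)(C)[Si](Cl)(c1ccccc1)c1ccccc1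
Why: Routine silyl ether formation, with TBDPS chosen because it outlasts the later removal of the enol silane and can still be taken off at the end beside three acetates.

**Step 12**
Reactants: 16 (but-2-yn-1-yloxy)(tert-butyl)diphenylsilane
Product: 18 (E)-tert-butyl[(3-iodobut-2-en-1-yl)oxy]diphenylsilane, via alkenylzirconocene chloride 17 (not isolated)
Conditions: Cp2Zr(H)Cl (excess), THF, rt, dark; I2, 0 °C
Reagents that add atoms: iodine, [I][I]
Why: In this hydrozirconation–iodination Zr–H adds syn with zirconium settling on the less hindered methyl-bearing alkyne carbon, and iodinolysis with retention then fixes the E geometry of the future C13=C14 bond.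

**Step 13**
Reactants: 14 6-(tert-butyldimethylsilyloxy)-13,14,15,16-tetranorlabda-5,8,11-trien-2α-ol; 18 (E)-tert-butyl[(3-iodobut-2-en-1-yl)oxy]diphenylsilane
Product: 20 15-(tert-butyldiphenylsilyloxy)-6-(tert-butyldimethylsilyloxy)labda-5,8,13E-trien-2α-ol, via bis(9-BBN) adduct 19 (not isolated)
Conditions: 9-BBN, THF, rt; then 18, PdCl2(dppf) (cat.), AsPh3, Cs2CO3, DMF–H2O, rt
Reagents that add atoms: none
Why: In this hydroboration and B-alkyl Suzuki–Miyaura coupling 9-BBN attacks only the monosubstituted C11=C12 alkene at C12, both ring alkenes being tetrasubstituted, and the alkylborane couples with the vinyl iodide with retention, forming C12–C13 and keeping the E geometry.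

**Step 14**
Reactants: 20 15-(tert-butyldiphenylsilyloxy)-6-(tert-butyldimethylsilyloxy)labda-5,8,13E-trien-2α-ol
Product: 21 15-(tert-butyldiphenylsilyloxy)-2α-hydroxylabda-8,13E-dien-6-one (5α-H)
Conditions: n-Bu4NF, AcOH, THF, −20 °C
Reagents that add atoms: none
Why: In this fluoride cleavage of a silyl enol ether with buffered protonation C5 takes its proton axially from the α face, because the β face is flanked by the axial C4β and C10β methyls, giving the trans-decalin that is also the more stable epimer, while the enol silane reacts far faster than the TBDPS alkyl ether and the acetic acid buffer keeps C8=C9 from moving into conjugation.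

**Step 15**
Reactants: 21 15-(tert-butyldiphenylsilyloxy)-2α-hydroxylabda-8,13E-dien-6-one
Product: 23 15-(tert-butyldiphenylsilyloxy)-2α,7α-dihydroxylabda-8,13E-dien-6-one, via dipotassium dienolate 22 (not isolated)
Conditions: KN(SiMe3)2 (2.3 equiv), THF, −78 °C; 2-(phenylsulfonyl)-3-phenyloxaziridine, −78 °C; AcOH, −78 °C
Reagents that add atoms: 2-(phenylsulfonyl)-3-phenyloxaziridine, O=S(=O)(N1OC1c2ccccc2)c3ccccc3
Why: In this Davis enolate hydroxylation the base removes the exposed, doubly activated C7 proton rather than the buried C5 proton, the dienolate reacts at its α-carbon C7, and the bulky oxaziridine approaches the α face away from the C10β and C4β methyls, which sets 7α-OH.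

**Step 16**
Reactants: 23 15-(tert-butyldiphenylsilyloxy)-2α,7α-dihydroxylabda-8,13E-dien-6-one
Product: 24 15-(tert-butyldiphenylsilyloxy)labda-8,13E-diene-2α,6β,7α-triol
Conditions: NaBH4, MeOH–THF, −20 °C
Reagents that add atoms: none
Why: In this borohydride reduction the β face of the C6 carbonyl is closed by the syn-axial C4β and C10β methyls, so hydride enters from the α face and gives the axial 6β-alcohol, and the fast cold reduction removes the ketol before it can epimerise or shift.

**Step 17**
Reactants: 24 15-(tert-butyldiphenylsilyloxy)labda-8,13E-diene-2α,6β,7α-triol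
Product: 25 2α,6β,7α-triacetoxy-15-(tert-butyldiphenylsilyloxy)labda-8,13E-diene
Conditions: Ac2O (excess), DMAP, pyridine, 50 °C
Reagents that add atoms: acetic anhydride, CC(=O)OC(C)=O
Why: DMAP-catalysed acetylation esterifies all three secondary alcohols with retention because no C–O bond is broken, and warming with excess reagent is needed only for the axial, doubly flanked 6β-hydroxyl.

**Step 18**
Reactants: 25 2α,6β,7α-triacetoxy-15-(tert-butyldiphenylsilyloxy)labda-8,13E-diene
Product: 26 2α,6β,7α-triacetoxylabda-8,13E-dien-15-ol (CNP0305346.2)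
Conditions: HF·pyridine, pyridine, THF, 0 °C → rt
Reagents that add atoms: none
Why: Fluoride desilylation with buffered HF·pyridine cleaves the primary allylic TBDPS ether under mildly acidic conditions in which the acetates should neither hydrolyse nor migrate.

**Compound list**
1 | (4R,6R)-4-hydroxy-2,2,6-trimethylcyclohexan-1-one (actinol) | O[C@H]1CC(C)(C)C(=O)[C@H](C)C1 | starting material
2 | (4R,6R)-4-(tert-butyldimethylsilyloxy)-2,2,6-trimethylcyclohexan-1-one | CC(C)(C)[Si](C)(C)O[C@H]1CC(C)(C)C(=O)[C@H](C)C1 | intermediate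
3 | lithium (R)-4-(tert-butyldimethylsilyloxy)-2,6,6-trimethylcyclohex-1-en-1-olate | CC(C)(C)[Si](C)(C)O[C@H]1CC(C)(C)C(O[Li])=C(C)C1 | intermediate
4 | (R)-4-(tert-butyldimethylsilyloxy)-2,6,6-trimethylcyclohex-1-en-1-yl trifluoromethanesulfonate | CC(C)(C)[Si](C)(C)O[C@H]1CC(C)(C)C(OS(=O)(=O)C(F)(F)F)=C(C)C1 | intermediate
5 | tributyl(1-ethoxyvinyl)stannane | CCOC(=C)[Sn](CCCC)(CCCC)CCCC | starting material
6 | (R)-tert-butyl{[4-(1-ethoxyvinyl)-3,5,5-trimethylcyclohex-3-en-1-yl]oxy}dimethylsilane | CC(C)(C)[Si](C)(C)O[C@H]1CC(C)(C)C(C(=C)OCC)=C(C)C1 | intermediate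
7 | (R)-1-(4-hydroxy-2,6,6-trimethylcyclohex-1-en-1-yl)ethan-1-one | O[C@H]1CC(C)(C)C(C(C)=O)=C(C)C1 | intermediate
8 | but-2-ynoic acid | CC#CC(=O)O | starting material
9 | (R)-4-acetyl-3,5,5-trimethylcyclohex-3-en-1-yl but-2-ynoate | CC#CC(=O)O[C@H]1CC(C)(C)C(C(C)=O)=C(C)C1 | intermediate
10 | (R)-4-[1-(tert-butyldimethylsilyloxy)vinyl]-3,5,5-trimethylcyclohex-3-en-1-yl but-2-ynoate | CC#CC(=O)O[C@H]1CC(C)(C)C(C(=C)O[Si](C)(C)C(C)(C)C)=C(C)C1 | intermediate
11 | 6-(tert-butyldimethylsilyloxy)drima-5,8-dien-11,2α-olide (10β-methyl) | O=C1O[C@H]2CC(C)(C)C3=C(O[Si](C)(C)C(C)(C)C)CC(C)=C1[C@@]3(C)C2 | intermediate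
12 | 6-(tert-butyldimethylsilyloxy)drima-5,8-diene-2α,11-diol | O[C@H]1CC(C)(C)C2=C(O[Si](C)(C)C(C)(C)C)CC(C)=C(CO)[C@@]2(C)C1 | intermediate
13 | 2α-hydroxy-6-(tert-butyldimethylsilyloxy)drima-5,8-dien-11-al | O[C@H]1CC(C)(C)C2=C(O[Si](C)(C)C(C)(C)C)CC(C)=C(C=O)[C@@]2(C)C1 | intermediate
14 | 6-(tert-butyldimethylsilyloxy)-13,14,15,16-tetranorlabda-5,8,11-trien-2α-ol | O[C@H]1CC(C)(C)C2=C(O[Si](C)(C)C(C)(C)C)CC(C)=C(C=C)[C@@]2(C)C1 | intermediate
15 | but-2-yn-1-ol | CC#CCO | starting material
16 | (but-2-yn-1-yloxy)(tert-butyl)diphenylsilane | CC#CCO[Si](c1ccccc1)(c1ccccc1)C(C)(C)C | intermediate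
17 | chlorobis(cyclopentadienyl)[(E)-4-(tert-butyldiphenylsilyloxy)but-2-en-2-yl]zirconium | Cl[Zr](C1C=CC=C1)(C1C=CC=C1)/C(C)=C/CO[Si](c1ccccc1)(c1ccccc1)C(C)(C)C | intermediate
18 | (E)-tert-butyl[(3-iodobut-2-en-1-yl)oxy]diphenylsilane | I/C(C)=C/CO[Si](c1ccccc1)(c1ccccc1)C(C)(C)C | intermediate
19 | 12-(9-borabicyclo[3.3.1]nonan-9-yl)-2α-(9-borabicyclo[3.3.1]nonan-9-yloxy)-6-(tert-butyldimethylsilyloxy)-13,14,15,16-tetranorlabda-5,8-diene | C1CCC2CCCC1B2O[C@H]3CC(C)(C)C4=C(O[Si](C)(C)C(C)(C)C)CC(C)=C(CCB5C6CCCC5CCC6)[C@@]4(C)C3 | intermediate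
20 | 15-(tert-butyldiphenylsilyloxy)-6-(tert-butyldimethylsilyloxy)labda-5,8,13E-trien-2α-ol | O[C@H]1CC(C)(C)C2=C(O[Si](C)(C)C(C)(C)C)CC(C)=C(CC/C(C)=C/CO[Si](c3ccccc3)(c3ccccc3)C(C)(C)C)[C@@]2(C)C1 | intermediate
21 | 15-(tert-butyldiphenylsilyloxy)-2α-hydroxylabda-8,13E-dien-6-one (5α-H) | O[C@H]1CC(C)(C)[C@@H]2C(=O)CC(C)=C(CC/C(C)=C/CO[Si](c3ccccc3)(c3ccccc3)C(C)(C)C)[C@@]2(C)C1 | intermediate
22 | dipotassium 2α-alkoxide 6,8-dien-6-olate of 21 | [K]O[C@H]1CC(C)(C)[C@@H]2C(O[K])=CC(C)=C(CC/C(C)=C/CO[Si](c3ccccc3)(c3ccccc3)C(C)(C)C)[C@@]2(C)C1 | intermediate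
23 | 15-(tert-butyldiphenylsilyloxy)-2α,7α-dihydroxylabda-8,13E-dien-6-one | O[C@H]1CC(C)(C)[C@@H]2C(=O)[C@@H](O)C(C)=C(CC/C(C)=C/CO[Si](c3ccccc3)(c3ccccc3)C(C)(C)C)[C@@]2(C)C1 | intermediate
24 | 15-(tert-butyldiphenylsilyloxy)labda-8,13E-diene-2α,6β,7α-triol | O[C@H]1CC(C)(C)[C@@H]2[C@H](O)[C@@H](O)C(C)=C(CC/C(C)=C/CO[Si](c3ccccc3)(c3ccccc3)C(C)(C)C)[C@@]2(C)C1 | intermediate
25 | 2α,6β,7α-triacetoxy-15-(tert-butyldiphenylsilyloxy)labda-8,13E-diene | CC(=O)O[C@H]1CC(C)(C)[C@@H]2[C@H](OC(C)=O)[C@@H](OC(C)=O)C(C)=C(CC/C(C)=C/CO[Si](c3ccccc3)(c3ccccc3)C(C)(C)C)[C@@]2(C)C1 | intermediate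
26 | (2S,5S,6S,7S,10S)-2α,6β,7α-triacetoxylabda-8,13E-dien-15-ol (CNP0305346.2) | CC(=O)O[C@H]1CC(C)(C)[C@@H]2[C@H](OC(C)=O)[C@@H](OC(C)=O)C(C)=C(CC/C(C)=C/CO)[C@@]2(C)C1 | target

**Step count**
Total step count: 18.
Longest linear sequence: 16 (steps 1–10 and 13–18, from actinol).

**Steps most likely to fail**

**Step 7.**
- Risk: the cycloaddition may stall. The diene is twisted by the C4 methyls and the C10 methyl, the ester must leave its preferred conformation to span the bridge, and a methyl-capped ynoate is only a modest dienophile.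
- Risk: on long heating the 1,5-hydrogen shift from the C10 methyl to C7, or loss of the enol silane, may take over.
- Fallback: it sets out from 7 and comes back at 11. It keeps the same two bonds and the same two rings but changes the dienophile.
- Alcohol 7 would be esterified (DCC, CH2Cl2) with commercial but-3-ynoic acid to (R)-4-acetyl-3,5,5-trimethylcyclohex-3-en-1-yl but-3-ynoate F1.
- TBSOTf/Et3N would move the alkyne to the allene and silylate the ketone in one operation, giving (R)-4-[1-(tert-butyldimethylsilyloxy)vinyl]-3,5,5-trimethylcyclohex-3-en-1-yl buta-2,3-dienoate F2.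
- The bent and more electrophilic C8=C9 bond of the allenoate should add to the same diene termini at a clearly lower temperature. This would give 6-(tert-butyldimethylsilyloxy)-9β-H-drima-5,8(12)-dien-11,2α-olide F3.
- DBU in CH2Cl2 would then draw the exocyclic alkene into conjugation with the lactone, erasing C9 and giving 11.

**Step 15** (together with the labile ketone 21 that feeds it).
- Risk: under strong base C8=C9 may drift into conjugation with C6.
- Risk: the dienolate may be attacked at C9 or from the β face.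
- Risk: the ketol may shift its carbonyl to C7, or the enolate may add to the sulfonimine.
- Fallback: it sets out from 20, never frees the ketone, and comes back at 23.
- A catalytic amount of Tf2NH in CH2Cl2 at low temperature would equilibrate the silyl enol ether by reversible protonation at C5 and loss of a C7 proton. The product would be 15-(tert-butyldiphenylsilyloxy)-6-(tert-butyldimethylsilyloxy)-5α-H-labda-6,8,13E-trien-2α-ol F4. This isomer should be favoured because it relieves the clash between the silyloxy group and the C4 methyls and gains diene conjugation.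
- Rubottom oxidation with dimethyldioxirane at −78 °C would epoxidise this most electron-rich alkene from the α face. This would give 6α,7α-epoxy-15-(tert-butyldiphenylsilyloxy)-6β-(tert-butyldimethylsilyloxy)labda-8,13E-dien-2α-ol F5.
- Buffered n-Bu4NF/AcOH would open F5 to 23.

**Step 3.**
- Risk: transmetalation between a palladium centre crowded by the two flanking substituted ring carbons and an α-substituted vinylstannane may be slow. Reduction or hydrolysis of the triflate, or destannylation, could then compete.
- Fallback: it sets out from 4 and comes back at 7.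
- Sonogashira coupling with (trimethylsilyl)acetylene (PdCl2(PPh3)2, CuI, Et3N, DMF) uses a slim partner that copes with such triflates. It would give (R)-tert-butyldimethyl({3,5,5-trimethyl-4-[(trimethylsilyl)ethynyl]cyclohex-3-en-1-yl}oxy)silane F6.
- K2CO3/MeOH would free the terminal enyne (R)-tert-butyl[(4-ethynyl-3,5,5-trimethylcyclohex-3-en-1-yl)oxy]dimethylsilane F7.
- Markovnikov hydration catalysed by Ph3PAuNTf2 in aqueous dioxane would give (R)-1-[4-(tert-butyldimethylsilyloxy)-2,6,6-trimethylcyclohex-1-en-1-yl]ethan-1-one F8.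
- 2 M HCl in THF would remove the silyl ether to give 7.

**Further compounds**
F1 | step 7 | (R)-4-acetyl-3,5,5-trimethylcyclohex-3-en-1-yl but-3-ynoate | C#CCC(=O)O[C@H]1CC(C)(C)C(C(C)=O)=C(C)C1
F2 | step 7 | (R)-4-[1-(tert-butyldimethylsilyloxy)vinyl]-3,5,5-trimethylcyclohex-3-en-1-yl buta-2,3-dienoate | C=C=CC(=O)O[C@H]1CC(C)(C)C(C(=C)O[Si](C)(C)C(C)(C)C)=C(C)C1
F3 | step 7 | 6-(tert-butyldimethylsilyloxy)-9β-H-drima-5,8(12)-dien-11,2α-olide | O=C1O[C@H]2CC(C)(C)C3=C(O[Si](C)(C)C(C)(C)C)CC(=C)[C@@H]1[C@@]3(C)C2
F4 | step 15 | 15-(tert-butyldiphenylsilyloxy)-6-(tert-butyldimethylsilyloxy)-5α-H-labda-6,8,13E-trien-2α-ol | O[C@H]1CC(C)(C)[C@@H]2C(O[Si](C)(C)C(C)(C)C)=CC(C)=C(CC/C(C)=C/CO[Si](c3ccccc3)(c3ccccc3)C(C)(C)C)[C@@]2(C)C1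
F5 | step 15 | 6α,7α-epoxy-15-(tert-butyldiphenylsilyloxy)-6β-(tert-butyldimethylsilyloxy)labda-8,13E-dien-2α-ol | O[C@H]1CC(C)(C)[C@@H]2[C@@]3(O[Si](C)(C)C(C)(C)C)O[C@H]3C(C)=C(CC/C(C)=C/CO[Si](c4ccccc4)(c4ccccc4)C(C)(C)C)[C@@]2(C)C1
F6 | step 3 | (R)-tert-butyldimethyl({3,5,5-trimethyl-4-[(trimethylsilyl)ethynyl]cyclohex-3-en-1-yl}oxy)silane | CC(C)(C)[Si](C)(C)O[C@H]1CC(C)(C)C(C#C[Si](C)(C)C)=C(C)C1
F7 | step 3 | (R)-tert-butyl[(4-ethynyl-3,5,5-trimethylcyclohex-3-en-1-yl)oxy]dimethylsilane | CC(C)(C)[Si](C)(C)O[C@H]1CC(C)(C)C(C#C)=C(C)C1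
F8 | step 3 | (R)-1-[4-(tert-butyldimethylsilyloxy)-2,6,6-trimethylcyclohex-1-en-1-yl]ethan-1-one | CC(C)(C)[Si](C)(C)O[C@H]1CC(C)(C)C(C(C)=O)=C(C)C1
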